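## Retrosynthetic overview

1. The target is traced back to a catalyst-controlled epoxidation of the C10=C11 prenyl alkene and angeloylation of O8 and O5; the side chain C8–C11 is grown on an isopropenyl group (ene chlorination, oxidation to the C7(=CH2)–C8 enal, Brown allylation, cross-metathesis).
2. The C3–C4 oxirane comes from hydroxyl-directed epoxidation of the all-cis cyclohexenol, which comes from Luche reduction of the enone (sets C5).
3. Carbocycle C1–C6 is closed at the C4–C5 bond from an open-chain 5-alkynal by an anti hydro-cyclization. The enabling feature is the unit C3(H)=C4(CH3)–C5(O) of ring C1–C6 (the C3–C4 oxirane read as an alkene): H on C3 and C5 on C4 lie trans across C3=C4, the retron of an anti addition of H and an aldehyde carbon to a but-2-ynyl alkyne C3≡C4.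
4. The alkynal comes from (S)-carvone: Eschenmoser–Tanabe fragmentation of its epoxide cuts the ring between the later C4 and C5 and keeps C1; in the open chain C6 is α to an aldehyde and is oxygenated under proline control, which gives the cis C1/C6 relation that is hard to set in the ring.
5. Ring order: carvone ring opened (step 2); ring C1–C6 closed (step 6); C3–C4 oxirane (step 9); C10–C11 oxirane (step 16).

Key step: step 6

Remarks:
- Locants are those of the target: ring C1 (carries the side chain), C2 (CH2), C3, C4 (CH3), C5 (O-angeloyl), C6 (OAc); chain C7 (=CH2), C8 (O-angeloyl), C9, C10, C11 (CMe2).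
- Assumption: the key step gives mainly the 5,6-trans alcohol, which is the structure written for its product; a cis epimer would be carried along, because both give the same enone in step 7.
- 1-Amino-2-phenylaziridinium acetate (step 2) and the L-series Shi ketone (step 16) are taken as available known reagents.

## Route

Step 1
Reactants: 1 (S)-(+)-carvone
Product: 2 (1S,4S,6S)-1-methyl-4-(prop-1-en-2-yl)-7-oxabicyclo[4.1.0]heptan-2-one
Conditions: 30% H2O2, aqueous NaOH (0.3 equiv), MeOH, 0 °C
Reagents that add atoms: hydrogen peroxide, OO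
Why: Weitz–Scheffer nucleophilic epoxidation touches only the electron-poor enone alkene and adds anti to the isopropenyl group; both new centers are consumed in step 2, so their configuration does not matter.

Step 2
Reactants: 2 carvone epoxide
Product: 4 (3R)-3-(prop-1-en-2-yl)hept-5-ynal, via aziridinyl hydrazone 3 (not isolated)
Conditions: 1-amino-2-phenylaziridinium acetate (1.1 equiv), CH2Cl2, 0 °C → rt
Reagents that add atoms: none
Why: Eschenmoser–Tanabe fragmentation in its N-aminoaziridine variant (the one used when an aldehyde is released): hydrazone 3 loses styrene and N2 while the epoxide opens, which cuts the ring between the carbons that become C4 and C5, gives the C3≡C4 alkyne and the C5 aldehyde, and leaves the C1 center untouched.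

Step 3
Reactants: 4 alkynal
Product: 7 (2R,3S)-3-(prop-1-en-2-yl)hept-5-yne-1,2-diol, via anilinooxy aldehyde 5 (not isolated), via anilinooxy alcohol 6 (not isolated)
Conditions: L-proline (20 mol%), PhNO (slow addition), CHCl3, 4 °C; then NaBH4, EtOH, 0 °C; then Zn, AcOH, rt
Reagents that add atoms: nitrosobenzene, O=Nc1ccccc1
Why: Proline-catalysed α-aminoxylation (enamine catalysis) is catalyst-controlled, L-proline delivering the oxygen to give the R center at C6 whatever the configuration at C1; NaBH4 removes the epimerisable aldehyde at once and zinc in acetic acid cleaves the N–O bond.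

Step 4
Reactants: 7 diol
Product: 9 (2R,3S)-3-(prop-1-en-2-yl)-1-(triethylsilyloxy)hept-5-yn-2-yl acetate, via primary silyl ether 8 (not isolated)
Conditions: TESCl (1.05 equiv), imidazole, CH2Cl2, −78 °C; then Ac2O, pyridine, 4-(dimethylamino)pyridine (cat.), 0 °C
Reagents that add atoms: chlorotriethylsilane, CC[Si](Cl)(CC)CC; acetic anhydride, CC(=O)OC(C)=O
Why: Selective silylation of the primary hydroxyl at low temperature followed by acetylation of the C6 hydroxyl in the same flask puts the final C6 acetate in place without ever exposing a free primary alcohol to which the acetyl group could migrate.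

Step 5
Reactants: 9 silyl ether acetate
Product: 10 (2R,3S)-1-oxo-3-(prop-1-en-2-yl)hept-5-yn-2-yl acetate
Conditions: (COCl)2, DMSO, CH2Cl2, −78 → −40 °C; Et3N, −78 → −20 °C
Reagents that add atoms: none
Why: Swern oxidation converts a primary triethylsilyl ether directly into the aldehyde (the chlorosulfonium salt cleaves the Si–O bond), and the cold amine treatment limits epimerisation at C6.

Step 6
Reactants: 10 α-acetoxy alkynal
Product: 11 (1R,2R,6S)-2-hydroxy-3-methyl-6-(prop-1-en-2-yl)cyclohex-3-en-1-yl acetate (expected major 5,6-trans epimer)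
Conditions: Pd(PCy3)2 (5 mol%), 2-propanol/1,4-dioxane (1:1), 70 °C
Reagents that add atoms: none
Why: Proposed new method: zerovalent palladium coordinated to the but-2-ynyl alkyne attacks the hydrogen-bond-activated aldehyde carbon C5 through the distal, methyl-bearing alkyne carbon C4 on the face opposite to the metal (anti-Wacker-type oxidative addition), which gives a divalent C3-alkenylpalladium alkoxide with palladium trans to the new C4–C5 bond; exchange of the alkoxide with 2-propanol, β-hydride elimination (acetone) and C–H reductive elimination then put hydrogen on C3 and return zerovalent palladium. The closest known reaction type is the trans-selective arylative and alkylative cyclization of 5-alkynals with organoboron reagents under zerovalent palladium and PCy3, which gives 2,3-disubstituted cyclohex-2-en-1-ols; the only change proposed is that a hydride from the alcohol solvent, instead of a carbon group from boron, ends the cycle. Ring C1–C6 is closed in the 6-endo-dig mode, and only the anti addition puts the tether carbon C2 and C5 cis on the new C3=C4 double bond, as the six-membered ring demands. The new center C5 is expected to form mainly trans to the C6 acetate (pseudoaxial C5–O avoiding allylic strain with the C4 methyl), but no control is needed because steps 7 and 8 pass through the enone and set C5 afresh. The selectivities needed are endo over 5-exo closure and hydride transfer after, not before, C–C bond formation; the alkyl-capped alkyne with the bulky donor phosphine (the combination that gives endo products in the boron-terminated reaction), the three-atom tether C6–C1–C2, the acetoxy-activated aldehyde and the absence of any acid able to form a palladium hydride from zerovalent palladium should secure them.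

Step 7
Reactants: 11 cyclohexenol
Product: 12 (1R,6S)-3-methyl-2-oxo-6-(prop-1-en-2-yl)cyclohex-3-en-1-yl acetate
Conditions: Dess–Martin periodinane, CH2Cl2, 0 °C → rt
Reagents that add atoms: none
Why: Dess–Martin oxidation of the allylic alcohol converts both C5 epimers into one enone without base, so the α-acetoxy center C6 should not epimerise.

Step 8
Reactants: 12 enone
Product: 13 (1R,2S,6S)-2-hydroxy-3-methyl-6-(prop-1-en-2-yl)cyclohex-3-en-1-yl acetate
Conditions: NaBH4, CeCl3·7H2O, MeOH, −78 °C; AcOH quench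
Reagents that add atoms: none
Why: Luche reduction gives clean 1,2-reduction, and hydride adds axially from the ring face opposite to the C6 acetate and the C1 isopropenyl group (Felkin–Anh, anti to the C6–O bond), so the C5 hydroxyl should emerge cis to both.

Step 9
Reactants: 13 all-cis cyclohexenol
Product: 14 (1R,2R,3R,4S,6S)-2-hydroxy-1-methyl-4-(prop-1-en-2-yl)-7-oxabicyclo[4.1.0]heptan-3-yl acetate
Conditions: VO(acac)2 (5 mol%), t-BuOOH (in decane), CH2Cl2, 0 °C → rt
Reagents that add atoms: tert-butyl hydroperoxide, CC(C)(C)OO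
Why: Vanadium-catalysed hydroxyl-directed epoxidation delivers oxygen to the C3=C4 alkene from the face of the C5 hydroxyl (syn epoxy alcohol, sets C3 and C4), while the isopropenyl alkene, which has no allylic hydroxyl, is left alone.

Step 10
Reactants: 14 epoxy alcohol
Product: 15 (1S,2R,3R,4S,6S)-3-acetoxy-1-methyl-4-(prop-1-en-2-yl)-7-oxabicyclo[4.1.0]heptan-2-yl (Z)-2-methylbut-2-enoate
Conditions: angelic acid, 2,4,6-trichlorobenzoyl chloride, Et3N, toluene, rt; then 14, toluene, 75 °C
Reagents that add atoms: angelic acid, C/C=C(/C)C(=O)O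
Why: Yamaguchi-type mixed-anhydride esterification run without a nucleophilic catalyst should acylate the hindered C5 hydroxyl with retention of the (Z)-geometry of the angeloyl group, and the hydroxyl is capped as soon as it has directed the epoxidation.

Step 11
Reactants: 15 C5 angelate
Product: 16 (1S,2R,3R,4S,6S)-3-acetoxy-4-(3-chloroprop-1-en-2-yl)-1-methyl-7-oxabicyclo[4.1.0]heptan-2-yl (Z)-2-methylbut-2-enoate
Conditions: Ca(OCl)2, CO2 (solid), CH2Cl2/H2O, 0 °C
Reagents that add atoms: calcium hypochlorite, [Ca+2].[O-]Cl.[O-]Cl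
Why: Ene-type allylic chlorination with HOCl (generated from Ca(OCl)2 and CO2) converts an isopropenyl group into a 2-(chloromethyl)vinyl group, as known for carvone, and the electron-poor angelate alkene should not react.

Step 12
Reactants: 16 allylic chloride
Product: 17 (1S,2R,3R,4S,6S)-3-acetoxy-1-methyl-4-(3-oxoprop-1-en-2-yl)-7-oxabicyclo[4.1.0]heptan-2-yl (Z)-2-methylbut-2-enoate
Conditions: N-methylmorpholine N-oxide (3 equiv), KI (0.2 equiv), MeCN, rt → 40 °C
Reagents that add atoms: N-methylmorpholine N-oxide, C[N+]1([O-])CCOCC1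
Why: Kornblum-type oxidation with an amine N-oxide: iodide-assisted O-alkylation of the N-oxide by the allylic chloride and elimination give the 2-substituted acrolein under nearly neutral conditions that spare the esters and the epoxide.

Step 13
Reactants: 17 enal
Product: 18 (1S,2R,3R,4S,6S)-3-acetoxy-4-[(3S)-3-hydroxyhexa-1,5-dien-2-yl]-1-methyl-7-oxabicyclo[4.1.0]heptan-2-yl (Z)-2-methylbut-2-enoate
Conditions: (−)-Ipc2B(allyl) (pre-formed, salt-free, 1.5 equiv), Et2O, −78 °C; then ethanolamine, rt
Reagents that add atoms: (−)-B-allyldiisopinocampheylborane (from (+)-α-pinene), C=CCB(C1CC2CC(C1C)C2(C)C)C1CC2CC(C1C)C2(C)C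
Why: Brown allylboration adds to the aldehyde through a chair transition state under reagent control, the reagent derived from (+)-α-pinene attacking the Si face (as with benzaldehyde) to set 8S, while esters and epoxide are inert at −78 °C.

Step 14
Reactants: 18 homoallylic alcohol
Product: 19 (1S,2R,3R,4S,6S)-3-acetoxy-4-[(3S)-3-hydroxy-6-methylhepta-1,5-dien-2-yl]-1-methyl-7-oxabicyclo[4.1.0]heptan-2-yl (Z)-2-methylbut-2-enoate
Conditions: 2-methyl-2-butene (large excess), second-generation Grubbs catalyst RuCl2(=CHPh)(PCy3)(H2IMes) (5 mol%), CH2Cl2, 40 °C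
Reagents that add atoms: 2-methyl-2-butene, CC=C(C)C
Why: Olefin cross-metathesis with excess 2-methyl-2-butene converts the terminal allyl group into the prenyl group, while the 1,1-disubstituted C7 methylene and the trisubstituted angelate alkene are too hindered or electron-poor to react.

Step 15
Reactants: 19 prenyl alcohol
Product: 20 (1S,2R,3R,4S,6S)-3-acetoxy-1-methyl-4-[(3S)-6-methyl-3-{[(Z)-2-methylbut-2-enoyl]oxy}hepta-1,5-dien-2-yl]-7-oxabicyclo[4.1.0]heptan-2-yl (Z)-2-methylbut-2-enoate
Conditions: angelic acid, 2,4,6-trichlorobenzoyl chloride, Et3N, toluene, rt; then 19, toluene, 75 °C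
Reagents that add atoms: angelic acid, C/C=C(/C)C(=O)O
Why: The same catalyst-free mixed-anhydride (Yamaguchi-type) esterification as in step 10, here on the less hindered C8 hydroxyl, should give the second angelate without Z-to-E isomerisation.

Step 16
Reactants: 20 bis-angelate
Product: 21 target CNP0118696.1
Conditions: 1,2:4,5-di-O-isopropylidene-β-L-erythro-2,3-hexodiulo-2,6-pyranose (L-series Shi ketone, 30 mol%), Oxone (2KHSO5·KHSO4·K2SO4), K2CO3, Bu4NHSO4, MeCN/CH2(OMe)2/aqueous Na2B4O7 buffer, 0 °C
Reagents that add atoms: potassium peroxymonosulfate (active salt of Oxone), [K+].[O-]S(=O)(=O)OO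
Why: Shi asymmetric epoxidation: the chiral dioxirane epoxidises the electron-rich trisubstituted C10=C11 alkene through a spiro transition state under catalyst control (the L-series ketone should give 10S), whereas the C7 methylene next to an ester and the conjugated angelate alkenes react far more slowly.

## Compound list

1 | (S)-(+)-carvone, (5S)-2-methyl-5-(prop-1-en-2-yl)cyclohex-2-en-1-one | C=C(C)[C@@H]1CC(=O)C(C)=CC1 | starting material
2 | (1S,4S,6S)-1-methyl-4-(prop-1-en-2-yl)-7-oxabicyclo[4.1.0]heptan-2-one (oxirane trans to isopropenyl) | C=C(C)[C@@H]1CC(=O)[C@@]2(C)O[C@H]2C1 | intermediate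
3 | hydrazone of 2 with 1-amino-2-phenylaziridine (ring centers as in 2, aziridine carbon racemic) | C=C(C)[C@@H]1CC(=NN3CC3c4ccccc4)[C@@]2(C)O[C@H]2C1 | intermediate
4 | (3R)-3-(prop-1-en-2-yl)hept-5-ynal | C=C(C)[C@H](CC#CC)CC=O | intermediate
5 | (2R,3S)-2-(phenylaminooxy)-3-(prop-1-en-2-yl)hept-5-ynal | C=C(C)[C@H](CC#CC)[C@@H](ONc1ccccc1)C=O | intermediate
6 | (2R,3S)-2-(phenylaminooxy)-3-(prop-1-en-2-yl)hept-5-yn-1-ol | C=C(C)[C@H](CC#CC)[C@@H](ONc1ccccc1)CO | intermediate
7 | (2R,3S)-3-(prop-1-en-2-yl)hept-5-yne-1,2-diol | C=C(C)[C@H](CC#CC)[C@@H](O)CO | intermediate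
8 | (2R,3S)-3-(prop-1-en-2-yl)-1-(triethylsilyloxy)hept-5-yn-2-ol | C=C(C)[C@H](CC#CC)[C@@H](O)CO[Si](CC)(CC)CC | intermediate
9 | (2R,3S)-3-(prop-1-en-2-yl)-1-(triethylsilyloxy)hept-5-yn-2-yl acetate | C=C(C)[C@H](CC#CC)[C@@H](OC(C)=O)CO[Si](CC)(CC)CC | intermediate
10 | (2R,3S)-1-oxo-3-(prop-1-en-2-yl)hept-5-yn-2-yl acetate | C=C(C)[C@H](CC#CC)[C@@H](OC(C)=O)C=O | intermediate
11 | (1R,2R,6S)-2-hydroxy-3-methyl-6-(prop-1-en-2-yl)cyclohex-3-en-1-yl acetate (C5 hydroxyl trans to the C6 acetate) | C=C(C)[C@@H]1CC=C(C)[C@@H](O)[C@@H]1OC(C)=O | intermediate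
12 | (1R,6S)-3-methyl-2-oxo-6-(prop-1-en-2-yl)cyclohex-3-en-1-yl acetate (acetate cis to isopropenyl) | C=C(C)[C@@H]1CC=C(C)C(=O)[C@@H]1OC(C)=O | intermediate
13 | (1R,2S,6S)-2-hydroxy-3-methyl-6-(prop-1-en-2-yl)cyclohex-3-en-1-yl acetate (hydroxyl, acetate and isopropenyl all cis) | C=C(C)[C@@H]1CC=C(C)[C@H](O)[C@@H]1OC(C)=O | intermediate
14 | (1R,2R,3R,4S,6S)-2-hydroxy-1-methyl-4-(prop-1-en-2-yl)-7-oxabicyclo[4.1.0]heptan-3-yl acetate (oxirane, hydroxyl, acetate and isopropenyl all cis) | C=C(C)[C@@H]1C[C@@H]2O[C@]2(C)[C@H](O)[C@@H]1OC(C)=O | intermediate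
15 | (1S,2R,3R,4S,6S)-3-acetoxy-1-methyl-4-(prop-1-en-2-yl)-7-oxabicyclo[4.1.0]heptan-2-yl (Z)-2-methylbut-2-enoate | C=C(C)[C@@H]1C[C@@H]2O[C@]2(C)[C@H](OC(=O)/C(C)=C\C)[C@@H]1OC(C)=O | intermediate
16 | (1S,2R,3R,4S,6S)-3-acetoxy-4-(3-chloroprop-1-en-2-yl)-1-methyl-7-oxabicyclo[4.1.0]heptan-2-yl (Z)-2-methylbut-2-enoate | C=C(CCl)[C@@H]1C[C@@H]2O[C@]2(C)[C@H](OC(=O)/C(C)=C\C)[C@@H]1OC(C)=O | intermediate
17 | (1S,2R,3R,4S,6S)-3-acetoxy-1-methyl-4-(3-oxoprop-1-en-2-yl)-7-oxabicyclo[4.1.0]heptan-2-yl (Z)-2-methylbut-2-enoate | C=C(C=O)[C@@H]1C[C@@H]2O[C@]2(C)[C@H](OC(=O)/C(C)=C\C)[C@@H]1OC(C)=O | intermediate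
18 | (1S,2R,3R,4S,6S)-3-acetoxy-4-[(3S)-3-hydroxyhexa-1,5-dien-2-yl]-1-methyl-7-oxabicyclo[4.1.0]heptan-2-yl (Z)-2-methylbut-2-enoate | C=C([C@H](CC=C)O)[C@@H]1C[C@@H]2O[C@]2(C)[C@H](OC(=O)/C(C)=C\C)[C@@H]1OC(C)=O | intermediate
19 | (1S,2R,3R,4S,6S)-3-acetoxy-4-[(3S)-3-hydroxy-6-methylhepta-1,5-dien-2-yl]-1-methyl-7-oxabicyclo[4.1.0]heptan-2-yl (Z)-2-methylbut-2-enoate | C=C([C@H](CC=C(C)C)O)[C@@H]1C[C@@H]2O[C@]2(C)[C@H](OC(=O)/C(C)=C\C)[C@@H]1OC(C)=O | intermediate
20 | (1S,2R,3R,4S,6S)-3-acetoxy-1-methyl-4-[(3S)-6-methyl-3-{[(Z)-2-methylbut-2-enoyl]oxy}hepta-1,5-dien-2-yl]-7-oxabicyclo[4.1.0]heptan-2-yl (Z)-2-methylbut-2-enoate | C=C([C@H](CC=C(C)C)OC(=O)/C(C)=C\C)[C@@H]1C[C@@H]2O[C@]2(C)[C@H](OC(=O)/C(C)=C\C)[C@@H]1OC(C)=O | intermediate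
21 | CNP0118696.1, (1S,2R,3R,4S,6S)-3-acetoxy-4-[(3S)-4-[(2S)-3,3-dimethyloxiran-2-yl]-3-{[(Z)-2-methylbut-2-enoyl]oxy}but-1-en-2-yl]-1-methyl-7-oxabicyclo[4.1.0]heptan-2-yl (Z)-2-methylbut-2-enoate | C=C([C@H](C[C@@H]1OC1(C)C)OC(=O)/C(C)=C\C)[C@@H]1C[C@@H]2O[C@]2(C)[C@H](OC(=O)/C(C)=C\C)[C@@H]1OC(C)=O | target

## Step count and risks

Total step count: 16. Longest linear sequence: 16 steps from (S)-carvone (the route is fully linear).

Steps most likely to fail:

1. Step 6 (key step, proposed method). What may go wrong: a palladium hydride forms ahead of C–C bond formation (syn hydropalladation, semireduction of the alkyne), closure runs through C3 (5-exo), or the cycle stalls at the alkenylpalladium stage. The fallback uses known reactions, sets out from 10 and comes back at 11. Trans-hydrostannation of the alkyne (Bu3SnH, [Cp*RuCl]4 cat., CH2Cl2) should give, after removal of the C3-stannylated regioisomer, (2R,3S,5Z)-1-oxo-3-(prop-1-en-2-yl)-6-(tributylstannyl)hept-5-en-2-yl acetate F1. Iodine (CH2Cl2, 0 °C) exchanges tin for iodine with retention to give (2R,3S,5Z)-6-iodo-1-oxo-3-(prop-1-en-2-yl)hept-5-en-2-yl acetate F2. Nozaki–Hiyama–Kishi cyclization (CrCl2, NiCl2 cat., DMSO, rt) of this iodide, whose C4–I bond is cis to the tether, forms the same C4–C5 bond and gives 11; either C5 epimer serves, since step 7 follows.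

2. Step 10. What may go wrong: acylation of the hindered C5 hydroxyl is slow, so that Z-to-E isomerisation of the angeloyl group and migration of the acetyl group from O6 to O5 compete. The fallback sets out from 14 and comes back at 15. Esterification with 2-[bis(2,2,2-trifluoroethoxy)phosphoryl]propanoic acid (DCC, 4-(dimethylamino)pyridine cat., CH2Cl2) should give (1S,2R,3R,4S,6S)-3-acetoxy-1-methyl-4-(prop-1-en-2-yl)-7-oxabicyclo[4.1.0]heptan-2-yl 2-[bis(2,2,2-trifluoroethoxy)phosphoryl]propanoate F3. Still–Gennari olefination with acetaldehyde (KN(SiMe3)2, 18-crown-6, THF, −78 °C) then builds the (Z)-2-methylbut-2-enoate on the oxygen and gives 15.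

3. Step 11. What may go wrong: the ene step removes the ring methine hydrogen at C1 instead of a methyl hydrogen, HOCl adds across the alkene, or chlorination goes too far. The fallback sets out from 15 and comes back at 17, so that 16 is bypassed. A Schenck ene reaction with singlet oxygen (O2, tetraphenylporphyrin, visible light, CH2Cl2, 0 °C) should give (1S,2R,3R,4S,6S)-3-acetoxy-4-(3-hydroperoxyprop-1-en-2-yl)-1-methyl-7-oxabicyclo[4.1.0]heptan-2-yl (Z)-2-methylbut-2-enoate F4. PPh3 reduces it to (1S,2R,3R,4S,6S)-3-acetoxy-4-(3-hydroxyprop-1-en-2-yl)-1-methyl-7-oxabicyclo[4.1.0]heptan-2-yl (Z)-2-methylbut-2-enoate F5, and MnO2 (CH2Cl2, rt) oxidises the primary allylic alcohol to enal 17.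

## Further compounds

F1 | step 6 | (2R,3S,5Z)-1-oxo-3-(prop-1-en-2-yl)-6-(tributylstannyl)hept-5-en-2-yl acetate | C=C(C)[C@H](C/C=C(/C)[Sn](CCCC)(CCCC)CCCC)[C@@H](OC(C)=O)C=O
F2 | step 6 | (2R,3S,5Z)-6-iodo-1-oxo-3-(prop-1-en-2-yl)hept-5-en-2-yl acetate | C=C(C)[C@H](C/C=C(/C)I)[C@@H](OC(C)=O)C=O
F3 | step 10 | (1S,2R,3R,4S,6S)-3-acetoxy-1-methyl-4-(prop-1-en-2-yl)-7-oxabicyclo[4.1.0]heptan-2-yl 2-[bis(2,2,2-trifluoroethoxy)phosphoryl]propanoate | C=C(C)[C@@H]1C[C@@H]2O[C@]2(C)[C@H](OC(=O)C(C)P(=O)(OCC(F)(F)F)OCC(F)(F)F)[C@@H]1OC(C)=O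
F4 | step 11 | (1S,2R,3R,4S,6S)-3-acetoxy-4-(3-hydroperoxyprop-1-en-2-yl)-1-methyl-7-oxabicyclo[4.1.0]heptan-2-yl (Z)-2-methylbut-2-enoate | C=C(COO)[C@@H]1C[C@@H]2O[C@]2(C)[C@H](OC(=O)/C(C)=C\C)[C@@H]1OC(C)=O
F5 | step 11 | (1S,2R,3R,4S,6S)-3-acetoxy-4-(3-hydroxyprop-1-en-2-yl)-1-methyl-7-oxabicyclo[4.1.0]heptan-2-yl (Z)-2-methylbut-2-enoate | C=C(CO)[C@@H]1C[C@@H]2O[C@]2(C)[C@H](OC(=O)/C(C)=C\C)[C@@H]1OC(C)=O
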